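**Retrosynthetic overview**
1. The C5 side chain is traced to 2-methylbut-3-en-2-ol (1), used as its tert-butyl carbonate 2.
2. Rings A, C and B are not built: the whole isoflavone skeleton is traced intact to genistein (3), a bulk soy isoflavone, so no ring is formed in the route.
3. The prenyl C–C bond comes from an aromatic Claisen transform of the tertiary allyl aryl ether 4 (made from 3 + 2 by O-allylation), passing through dienone 5 to isowighteone 6.
4. Key disconnection, made last: the C5'–OH carbon–oxygen bond of the catechol, by ortho-hydroxylation of the 4'-phenol of 6 through ortho-quinone 7 to the target 8.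
5. No protecting groups are used in the main line.

Assumption: the target has no stereocentre and no stereogenic double bond (the side-chain alkene carries two identical methyl groups), so the SMILES as given is the only stereoisomer and no stereocontrol is needed.

**Route**

Step 1
Reactants: 1 2-methylbut-3-en-2-ol
Product: 2 tert-butyl (2-methylbut-3-en-2-yl) carbonate
Conditions: n-BuLi (1.05 equiv), THF, −78 → 0 °C; then Boc2O (1.1 equiv), 0 °C → rt; aqueous work-up
Reagents that add atoms: di-tert-butyl dicarbonate (Boc2O), CC(C)(C)OC(=O)OC(=O)OC(C)(C)C
Why: O-acylation of a lithium alkoxide (mixed carbonate formation); the hindered tertiary allylic alkoxide attacks Boc2O cleanly and no stereocentre is involved.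

Step 2
Reactants: 3 genistein (5,7,4'-trihydroxyisoflavone); 2 tert-butyl (2-methylbut-3-en-2-yl) carbonate
Product: 4 4'-O-(2-methylbut-3-en-2-yl)genistein
Conditions: KOt-Bu (1.0 equiv), DMF/THF, 0 °C; then Pd(PPh3)4 (3 mol%), 2 (1.1 equiv), 0 °C, 1–2 h; AcOH (1.0 equiv) quench
Reagents that add atoms: none
Why: Tsuji–Trost allylic etherification: zerovalent palladium ionises 2 (loss of CO2) to a 1,1-dimethyl-π-allyl palladium cation plus tert-butoxide; with the acidic 7-OH already held as its potassium salt, the tert-butoxide deprotonates 4'-OH, and the more basic, more nucleophilic 4'-phenoxide of the dianion attacks the substituted allyl terminus (kinetic branched ether at 0 °C, short time), while the chelated 5-OH stays out; no stereocentre is formed.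

Step 3
Reactants: 4 4'-O-(2-methylbut-3-en-2-yl)genistein
Product: 6 isowighteone (3'-prenylgenistein), via ortho-dienone 5 (not isolated)
Conditions: PhNEt2, 130 °C, Ar, 3 h
Reagents that add atoms: none
Why: Aromatic Claisen rearrangement ([3,3]-sigmatropic shift, accelerated by the gem-dimethyl group) delivers the allyl unit with inversion to either of the two equivalent ortho carbons, and dienone 5 tautomerises to the phenol; the basic solvent suppresses acid-catalysed chroman formation, and the transient sp3 centre of 5 is lost on rearomatisation.

Step 4
Reactants: 6 isowighteone (3'-prenylgenistein)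
Product: 8 glycyrrhisoflavone (5,7,3',4'-tetrahydroxy-5'-prenylisoflavone), via ortho-quinone 7 (not isolated)
Conditions: Cu(MeCN)4PF6 (10 mol%), N,N'-di-tert-butylethylenediamine (20 mol%), O2 (1 atm), 4 Å MS, CH2Cl2/acetone 3:1 (0.05 M), rt, 4–6 h; then L-ascorbic acid (3 equiv), degassed MeOH/H2O, Ar, 0 °C, 15 min; EDTA wash
Reagents that add atoms: dioxygen, O=O
Why: Proposed new method: tyrosinase-like aerobic ortho-hydroxylation of an unprotected prenylated polyphenol with in-flask reduction to the catechol; monovalent copper with the hindered diamine binds O2 as a side-on peroxo dicopper core (two divalent copper centres, in equilibrium with the bis-μ-oxo form of two trivalent copper centres), the 4'-phenol (the most electron-rich phenol of 6) binds as phenolate and is attacked by the electrophilic copper–oxygen core at its only free ortho carbon C5' (the other ortho carbon carries the prenyl group), and the copper-bound semiquinone/ortho-quinone 7 is reduced by ascorbic acid before it can tautomerise toward a quinone methide or be attacked by ring A of a second molecule; the para-acyl 7-OH and the hydrogen-bonded 5-OH are electron-poor phenols and should react far more slowly, and the isolated trisubstituted alkene should not be touched; closest known reaction type: copper/diamine/O2 ortho-oxygenation of simple monophenols to ortho-quinones and the enzymatic tyrosinase hydroxylation of 4'-hydroxyisoflavones, neither shown on a 3'-prenylated isoflavone with free ring A hydroxyls.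

**Compound list**
1 | 2-methylbut-3-en-2-ol | C=CC(C)(C)O | starting material
2 | tert-butyl (2-methylbut-3-en-2-yl) carbonate | C=CC(C)(C)OC(=O)OC(C)(C)C | intermediate
3 | genistein (5,7-dihydroxy-3-(4-hydroxyphenyl)chromen-4-one) | O=c1c(-c2ccc(O)cc2)coc2cc(O)cc(O)c12 | starting material
4 | 4'-O-(2-methylbut-3-en-2-yl)genistein (5,7-dihydroxy-3-[4-(2-methylbut-3-en-2-yloxy)phenyl]chromen-4-one) | C=CC(C)(C)Oc1ccc(-c2coc3cc(O)cc(O)c3c2=O)cc1 | intermediate
5 | ortho-dienone: 5,7-dihydroxy-3-[3-(3-methylbut-2-enyl)-4-oxocyclohexa-1,5-dien-1-yl]chromen-4-one (prenyl and H on the sp3 ring carbon, racemic, transient) | CC(C)=CCC1C=C(c2coc3cc(O)cc(O)c3c2=O)C=CC1=O | intermediate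
6 | isowighteone (5,7-dihydroxy-3-[4-hydroxy-3-(3-methylbut-2-enyl)phenyl]chromen-4-one) | CC(C)=CCc1cc(-c2coc3cc(O)cc(O)c3c2=O)ccc1O | intermediate
7 | ortho-quinone: 5,7-dihydroxy-3-[5-(3-methylbut-2-enyl)-3,4-dioxocyclohexa-1,5-dien-1-yl]chromen-4-one | CC(C)=CCC1=CC(c2coc3cc(O)cc(O)c3c2=O)=CC(=O)C1=O | intermediate
8 | glycyrrhisoflavone (5,7-dihydroxy-3-[3,4-dihydroxy-5-(3-methylbut-2-enyl)phenyl]chromen-4-one) | CC(C)=CCc1cc(-c2coc3cc(O)cc(O)c3c2=O)cc(O)c1O | target

**Step count**
Total steps: 4. Longest linear sequence: 4 (1 → 2 → 4 → 6 → 8); 3 steps from genistein.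

**Three steps most likely to fail**

Step 4 (proposed new hydroxylation). The likely failures are oxygenation on ring A, copper being tied up by the 5-OH/C4=O chelating site, or amine-promoted decomposition of 7. The fallback is known chemistry with a different oxygen source and mechanism. It sets out from 6: 2-iodoxybenzoic acid (1.2 equiv) in DMF at rt binds the electron-rich 4'-phenol as an aryloxy-iodane (pentavalent iodine) and transfers oxygen to C5' by an intramolecular sigmatropic shift. This reagent leaves electron-poor and hydrogen-bonded phenols alone. It gives the same ortho-quinone 7, which is reduced in the same flask with aqueous Na2S2O4, and the fallback comes back to the route at 8. It makes no compound outside the list (none, F0).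

Step 2 (site-selective O-allylation of unprotected genistein). The likely failures are 7-O-allylation, C-allylation of ring A at C6/C8, or isomerisation to the linear prenyl ether. The fallback sets out from 3 and removes the ring A anion by temporary protection. The mono-potassium salt of 3 (KOt-Bu 1.0 equiv, DMF, 0 °C) is silylated with TIPSCl to 7-O-triisopropylsilylgenistein F1. Base-free Tsuji–Trost etherification of F1 with 2 and Pd(PPh3)4 in THF at 0 °C then gives 4'-O-(2-methylbut-3-en-2-yl)-7-O-triisopropylsilylgenistein F2, since 4'-OH is the only unchelated phenol left. Bu4NF/AcOH in THF at 0 °C removes the silyl group, and the fallback comes back to the route at 4.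

Step 3 (thermal Claisen with free acidic phenols). The likely failures are loss of isoprene back to genistein or cyclisation to a chroman. The fallback sets out from 4 and swaps the thermal rearrangement for a Lewis-acid-catalysed one on a masked substrate. Ac2O/pyridine/DMAP gives 5,7-di-O-acetyl-4'-O-(2-methylbut-3-en-2-yl)genistein F3, which is soluble in chloroform and free of acidic OH. Eu(fod)3 (10 mol%; fod = 6,6,7,7,8,8,8-heptafluoro-2,2-dimethyloctane-3,5-dionate) in CHCl3 at 60 °C effects the Claisen rearrangement to 5,7-di-O-acetylisowighteone F4. K2CO3 in MeOH at 0 °C cleaves the two acetates, and the fallback comes back to the route at 6.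

Further compounds
F0 | step 4 | none | none
F1 | step 2 | 7-O-triisopropylsilylgenistein | CC(C)[Si](Oc1cc(O)c2c(c1)occ(-c1ccc(O)cc1)c2=O)(C(C)C)C(C)C
F2 | step 2 | 4'-O-(2-methylbut-3-en-2-yl)-7-O-triisopropylsilylgenistein | C=CC(C)(C)Oc1ccc(-c2coc3cc(O[Si](C(C)C)(C(C)C)C(C)C)cc(O)c3c2=O)cc1
F3 | step 3 | 5,7-di-O-acetyl-4'-O-(2-methylbut-3-en-2-yl)genistein | C=CC(C)(C)Oc1ccc(-c2coc3cc(OC(C)=O)cc(OC(C)=O)c3c2=O)cc1
F4 | step 3 | 5,7-di-O-acetylisowighteone | CC(C)=CCc1cc(-c2coc3cc(OC(C)=O)cc(OC(C)=O)c3c2=O)ccc1O
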